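If the two mirror-image substrates were consumed at one pace, the excess of right-handed over left-handed substrate among what is left would stay at zero however far the flask ran. That symmetric case is the zero of the scale used here.

| flask | left-handed substrate | right-handed substrate | gas | free catalyst | remark | time |
|---|---|---|---|---|---|---|
| alpha | 0.27 M | 0.27 M | 17 mM (held) | 0.67 mol% | run made earlier |  |
| delta | 0.27 M | 0.27 M | 17 mM (held) | 1.5 mol% | run made earlier |  |
| flask | 0.27 M | 0.27 M | 17 mM (held) | 1 mol% |  | 20 h |

- alpha (time / h: right-handed substrate / %, left-handed substrate / %): 1.00: 46.0, 43.8; 1.50: 43.7, 40.5; 2.50: 39.7, 34.8; 4.00: 34.2, 27.4; 8.00: 22.5, 14.5; 12.0: 15.5, 7.8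
- delta (time / h: right-handed substrate / %, left-handed substrate / %): 0.833: 45.5, 43.5; 2.50: 36.5, 29.8; 4.00: 28.8, 20.6; 6.00: 19.2, 11.0; 10.0: 7.7, 2.5; 12.0: 5.0, 1.0

(standard deviation of a reading: 0.3 percentage points)

- free catalyst is single-handed; left-handed substrate and right-handed substrate are mirror images of each other, charged as a racemate, each of them at the stated concentration
- at the start none of the gas is in solution

- whether the excess of right-handed substrate over left-handed substrate among what is left of the two reaches 99 % by 20 h (no / yes)
- the highest excess of right-handed substrate over left-handed substrate among what is left of the two up to 20 h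

What do you read first? The last alpha reading gives 1.59. I call this s, the selectivity factor: the log of the fraction of c(left-handed substrate) remaining, divided by the same log for c(right-handed substrate). The symmetric case is s equal to one.

Why a ratio of logs? If each substrate's rate is its own constant times its own concentration times a factor common to both, that factor cancels, however it changes with time. The delta run, with more catalyst, reads 1.60 at 10.0 h.

How does s give the excess? Call the log of charged over remaining right-handed substrate the depth. The ratio of right-handed to left-handed substrate remaining is then exp((s − one) × depth).

Can the flask reach 99 %? That takes a depth of 9.03, with 0.0120 % of the right-handed charge remaining. The delta run, with more catalyst than this flask, stood at depth 2.30 after 12.0 h. But this flask runs to 20 h, so the depth there has to be reckoned.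

And the top? Scaling depth with loading and time gives 2.56 from delta and 2.91 from alpha, so an excess of 63.8 % to 69.5 %.

The weak spot? That scaling is a guess, and the two runs already disagree on it, but both depths stand below 9.03, so I say no.

The forecast answers no and gives a top of 66 %, within 58 % to 74 %, from a depth of 2.7, holding that “selectivity is unaffected”.

The flask gives no and a top of 59.6 %.

    partner + free catalyst + left-handed substrate → free catalyst + left-handed product (k = 3.44 M⁻² s⁻¹)
    partner + free catalyst + right-handed substrate → free catalyst + right-handed product (k = 2.16 M⁻² s⁻¹)
    partner + free catalyst → spent catalyst (k = 0.00214 M⁻¹ s⁻¹)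
    gas ⇌ partner, rate k4*(csat - [partner]) (kL = 0.00158 s⁻¹)

At 20.0 h the flask keeps 9.8 % of the charged right-handed substrate, a depth of 2.32 against the forecast's 2.7, and its free catalyst stands at 14.8 % of the catalyst charged. With s from alpha, that depth gives an excess of 59.4 %. A neighbouring flask, alike except for 1.7 mol% of free catalyst, keeps 2.0 % of the charged right-handed substrate, a depth of 3.92. The same s then gives 82.0 %, and that neighbouring flask's top is 82.1 %.

Readings and results were generated by integration from invented constants; scatter was added.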